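How slowly does G hand L on as Q? We carry that pace through flasks that differ in their L charge.

| flask | L | Z | G | remark | time |
|---|---|---|---|---|---|
| Thursday's | 0.022 M | 0.010 M | 3.5 mM | run made earlier |  |
| Wednesday's | 0.28 M | 0.010 M | 3.5 mM | run made earlier |  |
| west | 0.025 M | 0.0100 M | 3.5 mM |  | 6.0 h |
| south | 0.050 M | 0.0100 M | 3.5 mM |  | 6.0 h |
| south-east | 0.10 M | 0.0100 M | 3.5 mM |  | 6.0 h |
| north | 0.20 M | 0.0100 M | 3.5 mM |  | 6.0 h |
| north-west | 0.40 M | 0.0100 M | 3.5 mM |  | 6.0 h |

| run | time / h | Q / % | L / % |
|---|---|---|---|
| Thursday's | 0.250 | 34.0 | 35.6 |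
| Thursday's | 0.333 | 43.1 | 25.0 |
| Thursday's | 0.500 | 55.1 | 12.1 |
| Thursday's | 0.833 | 65.0 | 1.8 |
| Thursday's | 1.33 | 67.9 | 0.2 |
| Thursday's | 2.00 | 68.5 | 0.2 |
| Thursday's | 3.00 | 68.3 | 0.6 |
| Wednesday's | 0.417 | 9.6 | 85.3 |
| Wednesday's | 0.833 | 19.3 | 76.0 |
| Wednesday's | 1.33 | 30.4 | 64.4 |
| Wednesday's | 1.50 | 34.0 | 60.5 |
| Wednesday's | 2.00 | 45.3 | 50.1 |
| Wednesday's | 2.50 | 56.6 | 38.7 |
| Wednesday's | 3.00 | 67.1 | 28.6 |

(each reading ± 0.3 percentage points)

- steps that have been proposed: L + Z -> E; J -> G + Q; L + G -> J
- "hardly changes" means that all values lie within two and a half points (for a concentration: within two and a half percent of the largest)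

- amount of Q at the end, in percent of the L charged for west, south, south-east, north, north-west, in this order
- how that number moves from the first to the last of them (rises, then falls / hardly changes / falls, then rises / rises all the way / falls all the way)

The first rung of the ladder is short. By the first reading of Wednesday's run, at 0.417 h, 5.10% of the L charged stands in neither L nor Q, while the charges of Z and G together make 4.82% of it. So we read Wednesday's Z as turned into E and its G as held in J, the resting state.

On the next rung, Wednesday's Q climbs in a straight line, from 19.3% at 0.833 h to 67.1% at 3.00 h. That gives 17.6 h⁻¹ of L passed per G and per hour, the turnover pace. A charge divided by this pace and by G is its clearing time.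

Thursday's run stops on another rung: L ends first, and its loss of 31.5% of the L charged is 69.3% of Z's charge. West, charged a little above Thursday's run, should land just over that plateau.

The last rung is the time allowed, 6.0 h. The loss can't exceed Z's charge, so a flask that finishes ends with Q of at least 80.0% for south, 90.0% for south-east and 95.0% for north. North's clearing time is 3.24 h, well inside the time. North-west's is 6.48 h, beyond it, so the pace passes just 92.6% of that charge.

The forecast gives 70.3%, 80.2%, 90%, 95% and 91.5%, a row that rises, then falls, on the ground that “high L uses up Z quickly”. For north-west its value lies below ours.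

    L + Z → E (k = 0.0661 L mol⁻¹ s⁻¹)
    J → G + Q (k = 0.00544 s⁻¹)
    L + G → J (k = 0.367 L mol⁻¹ s⁻¹)

The flasks give 69.3%, 80.2%, 90.0%, 95.0% and 91.9%, and the row rises, then falls. At 6.00 h, north-west still holds 5.10% of its L, and our turnover share stands 0.70 percentage points above its Q. North's clearing time lies just past 3.00 h, when north still holds 8.82% of its L, and at 6.00 h north holds 0%.

(The data are calculated with constants of no real substance, noise included.)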